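The constants set the Ze step and the Ek step 15.0 kJ mol⁻¹ apart in activation energy, and I followed that gap from one temperature to the other.

    G + Z + E → Z + Ze (k1 = 150 M⁻² min⁻¹, Ea1 = 39.0 kJ mol⁻¹)
    G + Z + X → Z + Ek (k2 = 9.2 M⁻² min⁻¹, Ea2 = 54.0 kJ mol⁻¹)
    E + D ⇌ X + D, rate k3*[D]*[E] forward; the back reaction follows from the equilibrium constant (k3 = 270 M⁻¹ min⁻¹, Ea3 = 63.0 kJ mol⁻¹)
    Z → J (k4 = 7.3 × 10⁻⁶ min⁻¹, Ea4 = 130 kJ mol⁻¹)
    G + Uv → Z + Q (k5 = 0.039 M⁻¹ min⁻¹, Ea5 = 81.0 kJ mol⁻¹)
    (constants at 60 °C)

| flask | E | G | D | Uv | X | temperature | time |
|---|---|---|---|---|---|---|---|
| red | 20 mM | 60.0 mM | 1.2 mM | 100 µM | 20 mM | 35 °C | 8.0 h |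
| amber | 20 mM | 60.0 mM | 1.2 mM | 100 µM | 20 mM | 60 °C | 8.0 h |

1. which flask leads in excess of Ze over Ek ("all alike" within 1.5 percentage points) (red / amber / all alike)
2. excess of Ze over Ek at the end, red
3. excess of Ze over Ek at the end, amber

- Z is single-handed; E and X are mirror images of each other, charged as a racemate, each of them at the stated concentration
- all constants are for 60 °C and move with temperature by the activation energies
- an excess is the difference of the two amounts in percent of their sum
- an excess is below zero if the other one leads

Both product steps carry the same G and the same Z, so these cancel in the ratio of the two rates. With E and X equal, that ratio is the ratio of the two constants, the selectivity factor s, taken at each flask's temperature by the activation energies.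

amber: s = 16.3, excess = (s − one) / (s + one) = 88.4 %

red: s = 25.3, excess = (s − one) / (s + one) = 92.4 %

All of this needs E and X equal, and I tested that in two ways.

In the first way I let D hold them together and reckoned the racemisation count: the number of half-lives of the gap between E and X that fit into one half-life of E under the Ze step. Both directions of the turning close the gap, so its rate constant is twice the forward constant times D. For E, I set the whole Uv charge as Z and G at its charge. Neither can exceed that, so the real half-life of E is no shorter.

amber: gap 1.07 min, E 12.8 h, count 720

red: gap 6.77 min, E 40.2 h, count 356

Both counts lie far above one, so D keeps E and X together in both flasks.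

In the second way I struck D from the reckoning and asked how much E goes by the end, with Z growing out of Uv at G's charge. In red, E loses 0.695 %, so the pair stays equal to within that share and the same excess follows for a different reason. In amber, E loses 15.8 %, too much to call the two equal, and here the ways part. The second way is the one that cheats in amber, because the half-life of the gap is far shorter than that of E. So I kept both excesses and put red ahead by 4 percentage points.

The forecast named red, with 92.4 % for red and 88.4 % for amber, holding that “the lower activation energy of step 1 favours the colder red flask”.

The flask gave 92.4 % in red and 88.4 % in amber, and red led. In red at the end, with Z at 9.94 % of the catalyst charged, the half-life of E by the Ze step stood at 17 d, which is 3616 gap half-lives against the count of 356. The neighbour is red with 100 mM of G. Set as before, with the whole Uv charge as Z and G at its new charge, its racemisation count comes to 214, a floor for that flask that is lower than the 356 of red and still far above one, and its excess stood at 92.4 %.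

The numbers were drawn at random within sensible limits; the flask was simulated.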